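## The problem

(+)-Myristinin A (27) is a 2,4-trans flavan: benzo ring A is fused to pyran ring C, ring B (4-hydroxyphenyl) sits on C2, and a fourth ring D, a 3-dodecanoylphloroglucinol, is bonded through C1' to C4. The two stereocentres, C2 (S) and C4 (R), are 1,3-related on ring C. C2 can be set by a catalyst on a flat precursor, and its pseudo-equatorial aryl group then sends a nucleophile to the axial side of a planar C4, which is the trans arrangement wanted; the opposite order (C4 directing a closure at C2) drifts toward the diequatorial cis isomer. Two bonds are fragile: O1–C2 is a para-oxygenated benzylic aryl ether and C4–C1' is a diarylmethine bond between two electron-rich rings, so both ionise under strong Lewis or protic acid, and a flavanone intermediate also racemises under base by retro-oxa-Michael opening. The phenols on three rings therefore need protecting groups that leave under hydrogen or fluoride, not under boron trihalides. The C4–C1' junction is the crowded point, because C1' is flanked by two oxygens and the classical union must force a deactivated acylphloroglucinol onto a C4 cation. The oxygen pattern of ring D offers another way: C1' lies between the oxygen-bearing C2' and C6', so C1'–C6' with its oxygen is the two-carbon unit of an ynol ether on C4, and C2'–C3'–C4'–C5' with oxygens on C2' and C4' is the carbon chain of a 3-alkoxycyclobutenone. Because C3' and C5' become equivalent once ring D carries three free hydroxyls, the acyl group can be added afterwards without a regiochemical question.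

## Retrosynthesis

**27 ⇐ 26 ⇐ 25 (O–benzyl and O–silyl bonds).** The last cuts are three benzyl ethers (rings A, B, D) and one silyl ether (ring D). Hydrogenolysis and fluoride are chosen because neither touches O1–C2 or C4–C1'. An ethyl ether on O4', which the commercial cyclobutenone 15 would deliver directly, is rejected: it would lie next to a ketone already chelated by a free ortho hydroxyl and could only be cleaved by forcing boron trihalide treatment, which ring C would not survive. The spectator group is therefore changed to benzyl (see 17).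

**25 ⇐ 22 + 23 (C3'–acyl bond).** The dodecanoyl group comes from dodecanoyl chloride 23 after ring D exists. Carrying the ketone through the ring-forming step would load the ketene partner with a second electrophile. Phenol 22 has a single free hydroxyl with one open ortho carbon, so its magnesium salt 24 directs the acyl group without strong acid. Whether C3' or C5' is acylated is irrelevant for 27.

**22 ⇐ 14 + 17 (C1'–C2' and C5'–C6' bonds; ring D).** Ring D is taken apart into siloxyalkyne 14 (two carbons) and 3-benzyloxycyclobutenone 17 (four carbons, reacting as vinylketene 18). The neighbouring cut, C4–C1' by Friedel–Crafts attack of a phloroglucinol on cation 9, needs a hindered, deactivated nucleophile under acid and is reversible. Here C4 carries only a slim alkyne when its configuration is fixed, and ring D is then grown under neutral thermal conditions with C2 and C4 as spectators. The precursor is simpler by a whole ring. The forward reaction must be regioselective in one event, the ketene–alkyne [2+2] step.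

**17 ⇐ 15 + 16 (O–alkyl exchange).** Commercial 3-ethoxycyclobutenone 15 is converted to the benzyl vinylogous ester 17 with benzyl alcohol 16. This is one step on a side branch, and in return no ether in the route needs a Lewis acid for removal.

**14 ⇐ 11 (C(sp)–O bond).** The ynol oxygen is introduced by oxidising lithium acetylide 12 to ynolate 13 and silylating on oxygen. The alternative of carrying an ester through a homologation would place an acidic hydrogen on C4 next to a carbonyl. The alkyne route keeps C4–H merely propargylic.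

**11 ⇐ 7 + 8 (C4–C(sp) bond; C4 stereocentre).** Ionisation of flavan-4-ol 7 gives cation 9, which is captured by the alkynyl group of trifluoroborate 8 to give silylalkyne 10 and then 11. This is where C2 controls C4. The nucleophile is small, and the configuration of the alcohol in 7 is irrelevant.

**7 ⇐ 6 ⇐ 4 + 5 (C4–H; C2–aryl bond; C2 stereocentre).** The alcohol comes from flavanone 6. For 6, the C2–aryl bond is cut to chromone 4 and boronic acid 5, because rhodium-catalysed conjugate arylation sets C2 irreversibly under base-free conditions. Asymmetric oxa-Michael closure of a 2'-hydroxychalcone is reversible and gives only modest selectivity on unactivated substrates.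

**4 ⇐ 1 + 2 (C2 and O1–C2 of the chromone).** Chromone 4 arises from acetophenone 1 and the formamide acetal 2 through enaminone 3.

## Roads not taken

**Alternative 1:** The cut is O1–C2, made last. Rings B and D and the three-carbon chain come from the dihydrochalcone phloretin A1, ring A is added at its carbonyl carbon, and the open-chain 1,1,3-triarylpropane A2 already carries C4 as a stereocentre. In the key step a catalytic quinone oxidant, regenerated at an anode, removes hydride from the C2 methylene beside the 4-benzyloxyphenyl ring and the free C8a phenol traps the cation to give flavan tetrapivalate A3.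
- Merits: a cheap natural skeleton, no pre-oxidised C2, and no cation at C4, so the hindered ring-D junction is never made by Friedel–Crafts chemistry. In steps to ring C it is probably shorter than the chosen plan.
- Weak points: stereocontrol runs the unfavourable way, since C4 must dictate C2 in the capture of a benzylic cation that can re-ionise, and equilibration favours cis. C4–H is doubly benzylic and competes with C2–H for the oxidant, held back only by four pivalates. The C4 diarylmethine still needs its own asymmetric synthesis. Pivalate removal and ring-D acylation follow, with ring A competing.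
- Comparison: against its shorter ring-C construction, the chosen plan sets C2 by a catalyst, lets C2 control C4 in the direction that favours trans, and has no site-selectivity problem in an oxidation.

**Alternative 2:** The cuts are O1–C8a and C4–C4a. Ring A is supplied as the 3-chloroaryne A5 and the rest as the trans-2,4-diaryloxetane A4. The oxetane oxygen adds to the aryne carbon remote from chlorine, the oxetanium ion opens at the carbon bearing the trioxygenated ring, and the ortho aryl anion closes onto it, expanding the four-membered ring to ring C in A6.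
- Merits: two bonds and ring C in one convergent step, with ring D already attached and both stereocentres stored in a small building block. In convergence it beats the chosen plan.
- Weak points: an enantiopure trans oxetane with a very electron-rich aryl group on one carbon is laborious to make and prone to ionise. C4 passes through a planar cation inside a zwitterion, so trans is not guaranteed. The chlorine needed for aryne regiocontrol must be removed, the aryne precursor adds steps, and ring-D acylation remains.
- Comparison: the chosen plan sets against this a ring C made by standard flavanone chemistry, no halogen detour, and a key step that leaves both stereocentres untouched.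

**Alternative 3:** The cut is O1–C8a alone. Ring A of an open-chain diarylpropanol is oxidised to the para-quinol methyl ether dienone A7. The C2 hydroxyl adds 6-exo-trig to a β-carbon, and acid then expels the methoxy group and rearomatises ring A, giving flavan A8 with a free C7 hydroxyl.
- Merits: both stereocentres are made independently in the open chain and are not touched by ring closure, because the new bond goes to an sp2 carbon. This is stereochemically the most secure of the four routes and better than the chosen plan's reliance on diastereoselective capture of cation 9.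
- Weak points: a long route to the open-chain precursor. The oxidative dearomatisation must spare a tris(benzyloxy)phenyl ring that is more easily oxidised than the phenol. The quaternary carbon of A7 bears a substituent that can leave as a stabilised benzylic cation under the acid needed for rearomatisation. The free C7 hydroxyl must be reprotected or will compete in the acylation.
- Comparison: the chosen plan sets a shorter sequence and a ring-D construction under neutral conditions against this stereochemical advantage, and its minor cis isomer can be removed at 11.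

Key step: step 7

Remark on the chemistry: the sense of induction in step 2 is assumed to follow the usual model for rhodium–biaryl bisphosphine conjugate arylation, (S)-ligand giving the (2S)-flavanone; if the parent chromone shows the opposite sense, the (R)-ligand is used and nothing else changes.

Remark on the chemistry: the C4 descriptor changes between 10 (R), 11–14 (S) and 22–27 (R) only because the CIP rank of the C4 substituent changes; the 2,4-trans arrangement is the same throughout.

## Route

Step 1
Reactants: 1 1-[4-(benzyloxy)-2-hydroxyphenyl]ethan-1-one; 2 N,N-dimethylformamide dimethyl acetal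
Product: 4 7-(benzyloxy)-4H-chromen-4-one, via enaminone 3 (not isolated)
Conditions: 2 (1.5 equiv), toluene, 100 °C; then conc. HCl, CH2Cl2, 40 °C
Reagents that add atoms: none
Why: Enaminone formation at the acetyl methyl group, then acid-promoted conjugate addition of the phenol and loss of dimethylamine, is the standard enaminone route to 3-unsubstituted chromones; the benzyl ether tolerates both stages.

Step 2
Reactants: 4 7-(benzyloxy)-4H-chromen-4-one; 5 [4-(benzyloxy)phenyl]boronic acid
Product: 6 (2S)-7-(benzyloxy)-2-[4-(benzyloxy)phenyl]-2,3-dihydro-4H-chromen-4-one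
Conditions: 5 (2 equiv), [Rh(OH)(cod)]2 (cat.), (S)-MeO-F12-BIPHEP [(S)-6,6'-dimethoxy-2,2'-bis{bis(3,4,5-trifluorophenyl)phosphino}biphenyl], CH2Cl2/H2O, 20 °C
Reagents that add atoms: none
Why: Hayashi–Miyaura asymmetric 1,4-addition to a chromone; the aryl–rhodium species with the electron-poor bisphosphine inserts C2=C3 on one enantiotopic face, so C2 is set by the ligand, and the base-free room-temperature conditions keep the flavanone from racemising by retro-oxa-Michael opening.

Step 3
Reactants: 6 (2S)-flavanone
Product: 7 (2S,4S)-7-(benzyloxy)-2-[4-(benzyloxy)phenyl]-3,4-dihydro-2H-chromen-4-ol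
Conditions: NaBH4, THF/MeOH, −20 → 0 °C
Reagents that add atoms: none
Why: Borohydride reduction of a flavanone; axial hydride delivery to the half-chair with equatorial C2 aryl should give mainly the 2,4-cis alcohol, and since C4 becomes planar in step 4 any trans epimer is equally usable; the low temperature protects C2.

Step 4
Reactants: 7 (2S,4S)-flavan-4-ol; 8 potassium trifluoro[(trimethylsilyl)ethynyl]borate
Product: 11 (2S,4S)-7-(benzyloxy)-2-[4-(benzyloxy)phenyl]-4-ethynyl-3,4-dihydro-2H-chromene, via flavan-4-ylium ion 9 (not isolated), via trimethylsilylalkyne 10 (not isolated)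
Conditions: 8 (1.5 equiv), BF3·OEt2, CH2Cl2, −40 → 0 °C; then K2CO3, MeOH/THF, rt
Reagents that add atoms: none
Why: Lewis-acid-mediated substitution of an electron-rich benzylic alcohol by an alkynyltrifluoroborate: BF3 turns 8 into the alkynyldifluoroborane, which ionises the C4 hydroxyl to cation 9 (stabilised by O1 and the para 7-benzyloxy group) and transfers the alkynyl group; the C4 centre is set by C2, whose pseudo-equatorial aryl group leaves the axial trajectory open, so 10 should be mainly 2,4-trans; K2CO3/MeOH then removes the silyl group and the minor cis isomer is separated at 11.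

Step 5
Reactants: 11 (2S,4S)-4-ethynylflavan
Product: 14 (2S,4S)-7-(benzyloxy)-2-[4-(benzyloxy)phenyl]-4-({[tri(propan-2-yl)silyl]oxy}ethynyl)-3,4-dihydro-2H-chromene, via lithium acetylide 12 (not isolated), via lithium ynolate 13 (not isolated)
Conditions: LiN(SiMe3)2, THF, −78 °C; LiOOt-Bu [from t-BuOOH and LiN(SiMe3)2], −78 → 0 °C; then i-Pr3SiOTf, −78 °C
Reagents that add atoms: lithium tert-butyl peroxide, [Li+].CC(C)(C)O[O-] (made from tert-butyl hydroperoxide, CC(C)(C)OO; supplies the ynol oxygen); triisopropylsilyl trifluoromethanesulfonate, CC(C)[Si](OS(=O)(=O)C(F)(F)F)(C(C)C)C(C)C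
Why: Oxenoid oxidation of a lithium acetylide by a lithium alkyl peroxide to the ynolate, then O-silylation with a bulky silyl triflate, is the established route from terminal alkynes to triisopropylsiloxyalkynes; the amide base removes only the sp C–H, so the propargylic C4–H and the C4 configuration are not touched.

Step 6
Reactants: 15 3-ethoxycyclobut-2-en-1-one; 16 benzyl alcohol
Product: 17 3-(benzyloxy)cyclobut-2-en-1-one
Conditions: 16 (4 equiv), camphorsulfonic acid (cat.), neat, 30 °C, 50 mbar (ethanol stripped)
Reagents that add atoms: none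
Why: Acid-catalysed alkoxy exchange of a vinylogous ester (addition of the alcohol to the protonated enone, loss of ethanol, equilibrium driven by removing ethanol); it puts a hydrogenolysable benzyl group on the oxygen that becomes O4'.

Step 7
Reactants: 14 siloxyalkyne; 17 3-(benzyloxy)cyclobut-2-en-1-one
Product: 22 5-(benzyloxy)-2-[(2S,4R)-7-(benzyloxy)-2-[4-(benzyloxy)phenyl]-3,4-dihydro-2H-chromen-4-yl]-3-{[tri(propan-2-yl)silyl]oxy}phenol, via vinylketene 18 (not isolated), via vinylcyclobutenone 19 (not isolated), via dienylketene 20 (not isolated), via cyclohexadienone 21 (not isolated)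
Conditions: 17 (1.5–2 equiv), toluene, 80 °C then 110 °C, argon, base-washed glassware
Reagents that add atoms: none
Why: Danheiser benzannulation. On heating, 17 opens by 4π electrocyclic ring opening to vinylketene 18, whose carbonyl carbon is attacked by the nucleophilic β-carbon of ynol ether 14 (the carbon bonded to C4), so the regioselective [2+2] cycloaddition gives vinylcyclobutenone 19 with C1'–C2' and C5'–C6' formed. The strained ring of 19 reopens (second 4π opening) to dienylketene 20, which closes ring D by thermal disrotatory 6π electrocyclisation between the ketene carbon and the terminal methylene; cyclohexadienone 21 then tautomerises to phenol 22. The closest known reaction is the same cascade between 3-substituted cyclobutenones and triisopropylsiloxyalkynes, which gives resorcinol monosilyl ethers with the alkyne substituent between the two oxygens, including alkynes with a branched ring-bound substituent. No stereocentre is created: the sp3 carbon of 19 disappears on aromatisation, and C2 and C4 are spectators under neutral thermal conditions. The one selectivity needed, the orientation of the [2+2] step, is fixed by the polarisation of the silyl ynol ether and places C2'–OH (from the ketene carbonyl), C6'–OSi and C4'–OBn around C1'. An excess of the inexpensive partner 17 allows for self-reaction of 18.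

Step 8
Reactants: 22 ring-D phenol; 23 dodecanoyl chloride
Product: 25 1-{6-(benzyloxy)-3-[(2S,4R)-7-(benzyloxy)-2-[4-(benzyloxy)phenyl]-3,4-dihydro-2H-chromen-4-yl]-2-hydroxy-4-{[tri(propan-2-yl)silyl]oxy}phenyl}dodecan-1-one, via bromomagnesium phenolate 24 (not isolated)
Conditions: EtMgBr (1.0 equiv), Et2O, 0 °C; solvent exchanged for toluene; 23 (1.1 equiv), rt → 50 °C; aq. NH4Cl
Reagents that add atoms: none
Why: Ortho-specific C-acylation of a magnesium phenolate by an acyl chloride in a non-coordinating solvent (coordinated Friedel–Crafts acylation): magnesium holds the phenolate oxygen and the acyl chloride together and delivers the acyl group to the only free ortho carbon, C3', the most nucleophilic site of the molecule; no strong acid is present to strip the benzyl or silyl ethers or ionise C4–C1'.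

Step 9
Reactants: 25 acylated silyl ether
Product: 26 1-{6-(benzyloxy)-3-[(2S,4R)-7-(benzyloxy)-2-[4-(benzyloxy)phenyl]-3,4-dihydro-2H-chromen-4-yl]-2,4-dihydroxyphenyl}dodecan-1-one
Conditions: Bu4NF, AcOH, THF, 0 °C
Reagents that add atoms: none
Why: Fluoride cleavage of an aryl triisopropylsilyl ether; the phenol released is para to the acyl group and leaves readily, and the acetic acid buffer keeps the medium near neutral.

Step 10
Reactants: 26 tri-O-benzyl myristinin A
Product: 27 (+)-myristinin A [1-{2,4,6-trihydroxy-3-[(2S,4R)-7-hydroxy-2-(4-hydroxyphenyl)-3,4-dihydro-2H-chromen-4-yl]phenyl}dodecan-1-one]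
Conditions: H2 (1 atm), Pd/C (10%), EtOAc/MeOH, rt
Reagents that add atoms: none
Why: Hydrogenolysis of three aryl benzyl ethers over palladium; the hydrogen-bonded acylphloroglucinol ketone and the cyclic benzylic ether O1–C2 are expected to survive these mild, acid-free conditions, as is usual in flavan chemistry, so C2 and C4 stay intact.

## Compound list

1 | 1-[4-(benzyloxy)-2-hydroxyphenyl]ethan-1-one | CC(=O)c1ccc(OCc2ccccc2)cc1O | starting material
2 | N,N-dimethylformamide dimethyl acetal | COC(OC)N(C)C | starting material
3 | (E)-1-[4-(benzyloxy)-2-hydroxyphenyl]-3-(dimethylamino)prop-2-en-1-one | CN(C)/C=C/C(=O)c1ccc(OCc2ccccc2)cc1O | intermediate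
4 | 7-(benzyloxy)-4H-chromen-4-one | O=c1ccoc2cc(OCc3ccccc3)ccc12 | intermediate
5 | [4-(benzyloxy)phenyl]boronic acid | OB(O)c1ccc(OCc2ccccc2)cc1 | starting material
6 | (2S)-7-(benzyloxy)-2-[4-(benzyloxy)phenyl]-2,3-dihydro-4H-chromen-4-one | O=C1C[C@@H](c2ccc(OCc3ccccc3)cc2)Oc2cc(OCc3ccccc3)ccc21 | intermediate
7 | (2S,4S)-7-(benzyloxy)-2-[4-(benzyloxy)phenyl]-3,4-dihydro-2H-chromen-4-ol (2,4-cis) | O[C@H]1C[C@@H](c2ccc(OCc3ccccc3)cc2)Oc2cc(OCc3ccccc3)ccc21 | intermediate
8 | potassium trifluoro[(trimethylsilyl)ethynyl]borate | [K+].C[Si](C)(C)C#C[B-](F)(F)F | starting material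
9 | (2S)-7-(benzyloxy)-2-[4-(benzyloxy)phenyl]-3,4-dihydro-2H-chromen-4-ylium | [CH+]1C[C@@H](c2ccc(OCc3ccccc3)cc2)Oc2cc(OCc3ccccc3)ccc21 | intermediate
10 | {[(2S,4R)-7-(benzyloxy)-2-[4-(benzyloxy)phenyl]-3,4-dihydro-2H-chromen-4-yl]ethynyl}trimethylsilane (2,4-trans) | C[Si](C)(C)C#C[C@@H]1C[C@@H](c2ccc(OCc3ccccc3)cc2)Oc2cc(OCc3ccccc3)ccc21 | intermediate
11 | (2S,4S)-7-(benzyloxy)-2-[4-(benzyloxy)phenyl]-4-ethynyl-3,4-dihydro-2H-chromene (2,4-trans) | C#C[C@@H]1C[C@@H](c2ccc(OCc3ccccc3)cc2)Oc2cc(OCc3ccccc3)ccc21 | intermediate
12 | lithium acetylide of 11 | [Li]C#C[C@@H]1C[C@@H](c2ccc(OCc3ccccc3)cc2)Oc2cc(OCc3ccccc3)ccc21 | intermediate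
13 | lithium 2-[(2S,4S)-7-(benzyloxy)-2-[4-(benzyloxy)phenyl]-3,4-dihydro-2H-chromen-4-yl]ethyn-1-olate | [Li]OC#C[C@@H]1C[C@@H](c2ccc(OCc3ccccc3)cc2)Oc2cc(OCc3ccccc3)ccc21 | intermediate
14 | (2S,4S)-7-(benzyloxy)-2-[4-(benzyloxy)phenyl]-4-({[tri(propan-2-yl)silyl]oxy}ethynyl)-3,4-dihydro-2H-chromene (2,4-trans) | CC(C)[Si](OC#C[C@@H]1C[C@@H](c2ccc(OCc3ccccc3)cc2)Oc2cc(OCc3ccccc3)ccc21)(C(C)C)C(C)C | intermediate
15 | 3-ethoxycyclobut-2-en-1-one | CCOC1=CC(=O)C1 | starting material
16 | benzyl alcohol | OCc1ccccc1 | starting material
17 | 3-(benzyloxy)cyclobut-2-en-1-one | O=C1C=C(OCc2ccccc2)C1 | intermediate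
18 | 3-(benzyloxy)buta-1,3-dien-1-one | C=C(OCc1ccccc1)C=C=O | intermediate
19 | 4-[1-(benzyloxy)ethenyl]-2-(flavan-4-yl)-3-(triisopropylsilyloxy)cyclobut-2-en-1-one, flavanyl group configured as in 14, ring sp3 carbon undefined | C=C(OCc1ccccc1)C1C(=O)C([C@@H]2C[C@@H](c3ccc(OCc4ccccc4)cc3)Oc3cc(OCc4ccccc4)ccc32)=C1O[Si](C(C)C)(C(C)C)C(C)C | intermediate
20 | 5-(benzyloxy)-2-(flavan-4-yl)-3-(triisopropylsilyloxy)hexa-1,3,5-trien-1-one, C2 and C5 cis across C3=C4, flavanyl group as in 14 | C=C(OCc1ccccc1)/C=C(/O[Si](C(C)C)(C(C)C)C(C)C)C(=C=O)[C@@H]1C[C@@H](c2ccc(OCc3ccccc3)cc2)Oc2cc(OCc3ccccc3)ccc21 | intermediate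
21 | 5-(benzyloxy)-2-(flavan-4-yl)-3-(triisopropylsilyloxy)cyclohexa-2,4-dien-1-one, flavanyl group as in 14 | O=C1CC(OCc2ccccc2)=CC(O[Si](C(C)C)(C(C)C)C(C)C)=C1[C@@H]1C[C@@H](c2ccc(OCc3ccccc3)cc2)Oc2cc(OCc3ccccc3)ccc21 | intermediate
22 | 5-(benzyloxy)-2-[(2S,4R)-7-(benzyloxy)-2-[4-(benzyloxy)phenyl]-3,4-dihydro-2H-chromen-4-yl]-3-{[tri(propan-2-yl)silyl]oxy}phenol | Oc1cc(OCc2ccccc2)cc(O[Si](C(C)C)(C(C)C)C(C)C)c1[C@@H]1C[C@@H](c2ccc(OCc3ccccc3)cc2)Oc2cc(OCc3ccccc3)ccc21 | intermediate
23 | dodecanoyl chloride | CCCCCCCCCCCC(=O)Cl | starting material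
24 | bromomagnesium phenolate of 22 | Br[Mg]Oc1cc(OCc2ccccc2)cc(O[Si](C(C)C)(C(C)C)C(C)C)c1[C@@H]1C[C@@H](c2ccc(OCc3ccccc3)cc2)Oc2cc(OCc3ccccc3)ccc21 | intermediate
25 | 1-{6-(benzyloxy)-3-[(2S,4R)-7-(benzyloxy)-2-[4-(benzyloxy)phenyl]-3,4-dihydro-2H-chromen-4-yl]-2-hydroxy-4-{[tri(propan-2-yl)silyl]oxy}phenyl}dodecan-1-one | CCCCCCCCCCCC(=O)c1c(O)c([C@@H]2C[C@@H](c3ccc(OCc4ccccc4)cc3)Oc3cc(OCc4ccccc4)ccc32)c(O[Si](C(C)C)(C(C)C)C(C)C)cc1OCc1ccccc1 | intermediate
26 | 1-{6-(benzyloxy)-3-[(2S,4R)-7-(benzyloxy)-2-[4-(benzyloxy)phenyl]-3,4-dihydro-2H-chromen-4-yl]-2,4-dihydroxyphenyl}dodecan-1-one | CCCCCCCCCCCC(=O)c1c(O)c([C@@H]2C[C@@H](c3ccc(OCc4ccccc4)cc3)Oc3cc(OCc4ccccc4)ccc32)c(O)cc1OCc1ccccc1 | intermediate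
27 | (+)-myristinin A, 1-{2,4,6-trihydroxy-3-[(2S,4R)-7-hydroxy-2-(4-hydroxyphenyl)-3,4-dihydro-2H-chromen-4-yl]phenyl}dodecan-1-one | CCCCCCCCCCCC(=O)c1c(O)cc(O)c([C@@H]2C[C@@H](c3ccc(O)cc3)Oc3cc(O)ccc32)c1O | target

## Step count and least certain steps

Total: 10 steps. Longest linear sequence: 9 steps (1 → 27 through steps 1–5 and 7–10); step 6 is a one-step side branch.

**Step 7 (key step).** The benzyloxy-substituted vinylketene 18 may dimerise or be captured by the phenol of 22 (O-acylation) faster than it adds to the ynol ether, whose reacting carbon carries a branched substituent. The cascade may stall before the second ring opening. The ynol ether may undergo thermal 1,3-silyl shift to a silylketene.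
Fallback: ring D is attached ready-made. Phloroglucinol is C-acylated with 23 (AlCl3) to 1-(2,4,6-trihydroxyphenyl)dodecan-1-one F1. Flavan-4-ol 7 is ionised with catalytic acid (TsOH, dioxane) in the presence of F1, whose free ring carbon captures cation 9 on the axial side to give 7,4'-di-O-benzylmyristinin A F2. Hydrogenolysis (H2, Pd/C) of F2 rejoins the route at 27. It sets out from 7 and 23.

**Step 4.** Facial selectivity in the capture of the planar cation may be poor. Proton loss from C3 (elimination to the 2H-chromene) and reversible opening of O1–C2 (erosion at C2) compete if alkynyl transfer is slow.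
Fallback: a stronger carbon nucleophile and a different source of the ynolate. Flavan-4-ol 7 is treated with BF3·OEt2 and 1-ethoxy-1-(trimethylsilyloxy)ethene (Mukaiyama-type capture) to give ethyl 2-[(2S,4S)-7-(benzyloxy)-2-[4-(benzyloxy)phenyl]-3,4-dihydro-2H-chromen-4-yl]acetate F3. Two enolisation–bromination cycles [LiN(SiMe3)2; N-bromosuccinimide] give the α,α-dibromo ester F4. t-BuLi (4 equiv, THF, −78 → 0 °C) converts F4 by double bromine–lithium exchange and loss of ethoxide into ynolate 13, where the route is rejoined and silylation gives 14. It sets out from 7.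

**Step 5.** Oxygen transfer from the peroxide to the hindered acetylide may be incomplete. Silylation may occur on carbon (silylketene formation). Excess base may cause propargyl–allenyl equilibration at C4. The ynol ether may hydrolyse during isolation.
Fallback: the oxygen is introduced through hypervalent iodine chemistry. Alkyne 11 with PhI(OH)OTs gives the alkynyl(phenyl)iodonium tosylate F5. Catalytic CuOTf in MeCN collapses F5 to the alkynyl tosylate F6. MeLi attacks sulfur in F6 and releases ynolate 13, which is silylated as in step 5 to rejoin the route at 14. It sets out from 11.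

**Step 8.** Acylation may go to the phenolate oxygen and not to C3'. Hydrogen chloride released if the magnesium chelate breaks down could cause loss of the silyl ether or heterolysis of C4–C1'.
Fallback: the acyl carbon is introduced in two pieces under basic conditions. Phenol 22 is ortho-formylated (MgCl2, Et3N, paraformaldehyde, MeCN, Casnati–Skattebøl) to salicylaldehyde F7. Undecylmagnesium bromide (2.2 equiv) adds to give the benzylic alcohol F8 (epimers at the carbinol). MnO2 oxidises F8 to ketone 25, where the route is rejoined. It sets out from 22.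

**Step 2.** Insertion into the electron-rich 7-alkoxychromone may be sluggish, so that protodeboronation of 5 dominates. Any retro-oxa-Michael opening of 6 lowers the enantiomeric purity.
Fallback: resolution in place of asymmetric arylation. Ketone 1 and 4-(benzyloxy)benzaldehyde condense (KOH, EtOH, Claisen–Schmidt) to the 2'-hydroxychalcone F9. NaOAc in refluxing EtOH cyclises F9 to the racemic flavanone F10. Noyori transfer hydrogenation with RuCl(p-cymene)[(S,S)-TsDPEN] and HCO2H/Et3N reduces the (2S) enantiomer selectively to 7, where the route is rejoined, and leaves the (2R)-flavanone F11, which base re-racemises to F10 for recycling. It sets out from 1.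

**Step 6.** Acid may open the strained enone through attack of the alcohol at the carbonyl (ester formation). The exchange equilibrium may remain incomplete.
Fallback: 15 is hydrolysed with dilute aqueous HCl to cyclobutane-1,3-dione F12, and this vinylogous acid is O-benzylated with 16 under Mitsunobu conditions (PPh3, diisopropyl azodicarboxylate, THF, 0 °C) to rejoin the route at 17. It sets out from 15.

## Further compounds

F1 | step 7 | 1-(2,4,6-trihydroxyphenyl)dodecan-1-one | CCCCCCCCCCCC(=O)c1c(O)cc(O)cc1O
F2 | step 7 | 7,4'-di-O-benzylmyristinin A, 1-{3-[(2S,4R)-7-(benzyloxy)-2-[4-(benzyloxy)phenyl]-3,4-dihydro-2H-chromen-4-yl]-2,4,6-trihydroxyphenyl}dodecan-1-one | CCCCCCCCCCCC(=O)c1c(O)cc(O)c([C@@H]2C[C@@H](c3ccc(OCc4ccccc4)cc3)Oc3cc(OCc4ccccc4)ccc32)c1O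
F3 | step 4 | ethyl 2-[(2S,4S)-7-(benzyloxy)-2-[4-(benzyloxy)phenyl]-3,4-dihydro-2H-chromen-4-yl]acetate (2,4-trans) | CCOC(=O)C[C@@H]1C[C@@H](c2ccc(OCc3ccccc3)cc2)Oc2cc(OCc3ccccc3)ccc21
F4 | step 4 | ethyl 2,2-dibromo-2-[(2S,4R)-7-(benzyloxy)-2-[4-(benzyloxy)phenyl]-3,4-dihydro-2H-chromen-4-yl]acetate (2,4-trans) | CCOC(=O)C(Br)(Br)[C@@H]1C[C@@H](c2ccc(OCc3ccccc3)cc2)Oc2cc(OCc3ccccc3)ccc21
F5 | step 5 | {[7-(benzyloxy)-2-[4-(benzyloxy)phenyl]-3,4-dihydro-2H-chromen-4-yl]ethynyl}(phenyl)iodonium 4-methylbenzenesulfonate, C2 and C4 arranged as in 11 | Cc1ccc(S(=O)(=O)[O-])cc1.c1ccccc1[I+]C#C[C@@H]1C[C@@H](c2ccc(OCc3ccccc3)cc2)Oc2cc(OCc3ccccc3)ccc21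
F6 | step 5 | [7-(benzyloxy)-2-[4-(benzyloxy)phenyl]-3,4-dihydro-2H-chromen-4-yl]ethynyl 4-methylbenzenesulfonate, C2 and C4 arranged as in 11 | Cc1ccc(S(=O)(=O)OC#C[C@@H]2C[C@@H](c3ccc(OCc4ccccc4)cc3)Oc3cc(OCc4ccccc4)ccc32)cc1
F7 | step 8 | 6-(benzyloxy)-3-[(2S,4R)-7-(benzyloxy)-2-[4-(benzyloxy)phenyl]-3,4-dihydro-2H-chromen-4-yl]-2-hydroxy-4-{[tri(propan-2-yl)silyl]oxy}benzaldehyde | O=Cc1c(O)c([C@@H]2C[C@@H](c3ccc(OCc4ccccc4)cc3)Oc3cc(OCc4ccccc4)ccc32)c(O[Si](C(C)C)(C(C)C)C(C)C)cc1OCc1ccccc1
F8 | step 8 | 1-{6-(benzyloxy)-3-[(2S,4R)-7-(benzyloxy)-2-[4-(benzyloxy)phenyl]-3,4-dihydro-2H-chromen-4-yl]-2-hydroxy-4-{[tri(propan-2-yl)silyl]oxy}phenyl}dodecan-1-ol (carbinol epimers) | CCCCCCCCCCCC(O)c1c(O)c([C@@H]2C[C@@H](c3ccc(OCc4ccccc4)cc3)Oc3cc(OCc4ccccc4)ccc32)c(O[Si](C(C)C)(C(C)C)C(C)C)cc1OCc1ccccc1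
F9 | step 2 | (E)-1-[4-(benzyloxy)-2-hydroxyphenyl]-3-[4-(benzyloxy)phenyl]prop-2-en-1-one | O=C(/C=C/c1ccc(OCc2ccccc2)cc1)c1ccc(OCc2ccccc2)cc1O
F10 | step 2 | rac-7-(benzyloxy)-2-[4-(benzyloxy)phenyl]-2,3-dihydro-4H-chromen-4-one | O=C1CC(c2ccc(OCc3ccccc3)cc2)Oc2cc(OCc3ccccc3)ccc21
F11 | step 2 | (2R)-7-(benzyloxy)-2-[4-(benzyloxy)phenyl]-2,3-dihydro-4H-chromen-4-one | O=C1C[C@H](c2ccc(OCc3ccccc3)cc2)Oc2cc(OCc3ccccc3)ccc21
F12 | step 6 | cyclobutane-1,3-dione | O=C1CC(=O)C1
A1 | alternative 1 | phloretin, 3-(4-hydroxyphenyl)-1-(2,4,6-trihydroxyphenyl)propan-1-one | O=C(CCc1ccc(O)cc1)c1c(O)cc(O)cc1O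
A2 | alternative 1 | 2-{3-[4-(benzyloxy)phenyl]-1-[2-hydroxy-4-(pivaloyloxy)phenyl]propyl}benzene-1,3,5-triyl tripivalate, methine carbon arranged as C4 of the target | CC(C)(C)C(=O)Oc1cc(OC(=O)C(C)(C)C)cc(OC(=O)C(C)(C)C)c1[C@H](CCc1ccc(OCc2ccccc2)cc1)c1ccc(OC(=O)C(C)(C)C)cc1O
A3 | alternative 1 | 2,4-trans flavan tetrapivalate with ring-B benzyl ether | CC(C)(C)C(=O)Oc1cc(OC(=O)C(C)(C)C)cc(OC(=O)C(C)(C)C)c1[C@@H]1C[C@@H](c2ccc(OCc3ccccc3)cc2)Oc2cc(OC(=O)C(C)(C)C)ccc12
A4 | alternative 2 | trans-2-[4-(benzyloxy)phenyl]-4-[2,4,6-tris(benzyloxy)phenyl]oxetane, carbons arranged as C2 and C4 of the target | c1ccccc1COc1cc(OCc2ccccc2)cc(OCc2ccccc2)c1[C@@H]1C[C@@H](c2ccc(OCc3ccccc3)cc2)O1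
A5 | alternative 2 | 5-(benzyloxy)-3-chlorobenzyne | ClC1=CC(OCc2ccccc2)=CC#C1
A6 | alternative 2 | 5-chloro-7-(benzyloxy)-2-[4-(benzyloxy)phenyl]-4-[2,4,6-tris(benzyloxy)phenyl]chromane, 2,4-trans | c1ccccc1COc1cc(OCc2ccccc2)cc(OCc2ccccc2)c1[C@@H]1C[C@@H](c2ccc(OCc3ccccc3)cc2)Oc2cc(OCc3ccccc3)cc(Cl)c12
A7 | alternative 3 | 4-{3-[4-(benzyloxy)phenyl]-3-hydroxy-1-[2,4,6-tris(benzyloxy)phenyl]propyl}-4-methoxycyclohexa-2,5-dien-1-one, stereocentres arranged as C4 and C2 of the target | c1ccccc1COc1cc(OCc2ccccc2)cc(OCc2ccccc2)c1[C@H](C[C@H](O)c1ccc(OCc2ccccc2)cc1)C1(OC)C=CC(=O)C=C1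
A8 | alternative 3 | 2-[4-(benzyloxy)phenyl]-4-[2,4,6-tris(benzyloxy)phenyl]chroman-7-ol, 2,4-trans | c1ccccc1COc1cc(OCc2ccccc2)cc(OCc2ccccc2)c1[C@@H]1C[C@@H](c2ccc(OCc3ccccc3)cc2)Oc2cc(O)ccc12
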